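**Plan**
- Enabling feature: ring A is a 2-acylphloroglucinol (oxygen on C5, C7 and C8a, the C4 acyl carbon on C4a), i.e. the enol form of a cyclic triketide. Its C5–C6 bond can therefore be cut as a Claisen bond between an ester carbon (C5) on C4a and the methyl carbon (C6) of a C7 ketone, while C8 is still an sp3 chain carbon that already holds the prenyl group.
- Retrosynthetic cuts, in order: O7–CH3 and the ring B methoxymethyl ether; C5–C6 (ring A); C8–prenyl and C7–C8 of the side chain on C8a; C4a=C8a and O1–C8a (ring C); C2–C3 (aldol).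
- Forward order: aldol chain, then ring C as a 2-aryl-2,3-dihydropyran-4-one with CO2Me on C4a, then acetyl and prenyl on the C8 carbon, then ring A, then O-methylation and deprotection.
- Stereochemistry: C2 (S) is the only stereocentre of the target; it is set by a BINOL–titanium catalysed vinylogous Mukaiyama aldol and its C–O bond is never broken afterwards. The C8 centre of the ring-A precursor is uncontrolled and disappears on aromatisation.

Key step: step 6

Assumption: Ti(OiPr)4/(S)-BINOL is taken to direct the dienolate to the Si face of aryl aldehydes, which gives the (S)-carbinol; if the sense is the reverse, (R)-BINOL is used and nothing else changes.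
Assumption: the bis-silyl dienolate of methyl acetoacetate is taken as a purchased reagent (otherwise it is made from methyl acetoacetate by two routine silylations).

**Route**

Step 1
Reactants: 1 isovanillin (3-hydroxy-4-methoxybenzaldehyde)
Product: 2 4-methoxy-3-(methoxymethoxy)benzaldehyde
Conditions: MOMCl, K2CO3, acetone, 0 °C to rt
Reagents that add atoms: chloromethyl methyl ether, COCCl
Why: Williamson-type O-alkylation of the phenoxide masks the only acidic proton of ring B as an acetal that is inert to the amide bases used later.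

Step 2
Reactants: 2 4-methoxy-3-(methoxymethoxy)benzaldehyde; 3 1-methoxy-1,3-bis(trimethylsilyloxy)buta-1,3-diene
Product: 5 methyl (5S)-5-hydroxy-5-[4-methoxy-3-(methoxymethoxy)phenyl]-3-oxopentanoate, via bis-silyl aldol adduct 4 (not isolated)
Conditions: Ti(OiPr)4 (10 mol%), (S)-BINOL (10 mol%), 4 Å molecular sieves, THF, −78 °C to rt; then aq. citric acid, THF, 0 °C
Reagents that add atoms: none
Why: Catalytic asymmetric vinylogous Mukaiyama aldol, in which the titanium BINOLate binds the aldehyde and leaves its Si face open to the terminal carbon of the dienolate, so that the carbinol (the future C2) is formed as S; mild acid then removes both silyl groups.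

Step 3
Reactants: 5 methyl (5S)-5-hydroxy-5-[4-methoxy-3-(methoxymethoxy)phenyl]-3-oxopentanoate; 6 N,N-dimethylacetamide dimethyl acetal (1,1-dimethoxy-N,N-dimethylethanamine)
Product: 8 methyl (2S)-2-[4-methoxy-3-(methoxymethoxy)phenyl]-6-methyl-4-oxo-2,3-dihydro-4H-pyran-5-carboxylate, via enaminone 7 (not isolated)
Conditions: toluene, rt; then PPTS (10 mol%), 40 °C
Reagents that add atoms: none
Why: Amide-acetal condensation at the active methylene gives the enaminone, whose δ-hydroxyl adds to the enamine carbon and expels dimethylamine (intramolecular addition–elimination), a known one-pot dihydropyranone synthesis from δ-hydroxy β-keto esters that leaves the C2–O bond, and so the configuration, untouched.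

Step 4
Reactants: 8 methyl (2S)-2-[4-methoxy-3-(methoxymethoxy)phenyl]-6-methyl-4-oxo-2,3-dihydro-4H-pyran-5-carboxylate; 9 N-methoxy-N-methylacetamide
Product: 10 methyl (2S)-2-[4-methoxy-3-(methoxymethoxy)phenyl]-4-oxo-6-(2-oxopropyl)-2,3-dihydro-4H-pyran-5-carboxylate
Conditions: LiN(SiMe3)2 (1.2 equiv), THF, −78 °C; then 9, −78 to −20 °C; AcOH quench
Reagents that add atoms: none
Why: Vinylogous Claisen acylation: the methyl group on C6 of the pyranone is γ to both the ketone and the ester, so reversible deprotonation by the hindered amide should give the extended dienolate rather than the C3 enolate, and its terminal carbon adds to the N-methoxy-N-methyl amide, whose chelated adduct keeps the new ketone masked until the quench.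

Step 5
Reactants: 10 methyl (2S)-2-[4-methoxy-3-(methoxymethoxy)phenyl]-4-oxo-6-(2-oxopropyl)-2,3-dihydro-4H-pyran-5-carboxylate; 11 prenyl bromide (1-bromo-3-methylbut-2-ene)
Product: 12 methyl (2S)-2-[4-methoxy-3-(methoxymethoxy)phenyl]-6-(6-methyl-2-oxohept-5-en-3-yl)-4-oxo-2,3-dihydro-4H-pyran-5-carboxylate (both epimers at the side-chain carbon)
Conditions: K2CO3, acetone, rt
Reagents that add atoms: none
Why: C-alkylation of a vinylogous 1,3-dicarbonyl compound: the methylene between the side-chain ketone and the push-pull alkene is the only site that carbonate ionises, and its soft carbanion should take the allylic bromide by SN2 at carbon, which fixes the prenyl group on the future C8; the new centre is formed without control and is erased in step 6.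

Step 6
Reactants: 12 methyl (2S)-2-[4-methoxy-3-(methoxymethoxy)phenyl]-6-(6-methyl-2-oxohept-5-en-3-yl)-4-oxo-2,3-dihydro-4H-pyran-5-carboxylate
Product: 14 (2S)-5,7-dihydroxy-2-[4-methoxy-3-(methoxymethoxy)phenyl]-8-(3-methylbut-2-enyl)chroman-4-one, via triketone tautomer 13 (not isolated)
Conditions: LiN(SiMe3)2 (2.2 equiv), THF, −78 to −20 °C; AcOH quench at −78 °C
Reagents that add atoms: none
Why: Proposed new method: the first equivalent of LiN(SiMe3)2 removes the doubly activated C8–H of 12 and the second reversibly deprotonates the C6 methyl group of the resulting lithium enolate, whose terminal carbon adds to the ester carbonyl (C5) held syn to it across the C4a=C8a double bond; loss of methoxide gives triketone 13, which the liberated base enolises to the aromatic diphenoxide of 14. Ring A closes in a 6-(enolendo)-exo-trig Dieckmann mode, and the closest known reactions are the base-mediated Claisen cyclisation of 2-(2-oxopropyl)benzoates to naphthalene-1,3-diols and the Claisen-mode cyclisation of polyketo esters to acylphloroglucinols, neither of which has been run on a dihydropyranone that already carries ring C. No stereocentre is created: the epimeric C8 centre of 12 becomes an aromatic carbon and C2 is a spectator. The step needs C6 deprotonation to win over C3 deprotonation, because a C3 enolate can expel O1 and so racemise C2, and it needs C-acylation to win over O-acylation by the C7 enolate oxygen, which would give an enol lactone. The substrate helps in that the methyl group is the least hindered acidic site and C3 lies next to the lithium-chelated C4 oxygen that already bears charge, while reversible deprotonation lets the cyclising dianion alone be drained and the low temperature slows ring opening. Because C8 carries the prenyl group before ring A exists, no choice between C6 and C8 arises.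

Step 7
Reactants: 14 (2S)-5,7-dihydroxy-2-[4-methoxy-3-(methoxymethoxy)phenyl]-8-(3-methylbut-2-enyl)chroman-4-one
Product: 15 (2S)-5-hydroxy-7-methoxy-2-[4-methoxy-3-(methoxymethoxy)phenyl]-8-(3-methylbut-2-enyl)chroman-4-one
Conditions: MeOH, PPh3, DIAD, THF, 0 °C to rt
Reagents that add atoms: methanol, CO
Why: Mitsunobu etherification: the 7-hydroxyl is the more acidic and the only unchelated phenol, whereas the 5-hydroxyl is held in a hydrogen bond to the C4 carbonyl, and the neutral conditions avoid base-induced opening of ring C.

Step 8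
Reactants: 15 (2S)-5-hydroxy-7-methoxy-2-[4-methoxy-3-(methoxymethoxy)phenyl]-8-(3-methylbut-2-enyl)chroman-4-one
Product: 16 (2S)-5-hydroxy-2-(3-hydroxy-4-methoxyphenyl)-7-methoxy-8-(3-methylbut-2-enyl)chroman-4-one
Conditions: 3 M aq. HCl, MeOH, 45 °C
Reagents that add atoms: none
Why: Acid-catalysed acetal exchange removes the methoxymethyl ether; the prenyl group has no free ortho hydroxyl (O7 is methylated, the 5-hydroxyl is para), so no chroman can form, and the flavanone centre is stable to dilute acid.

**Compound list**
1 | isovanillin (3-hydroxy-4-methoxybenzaldehyde) | COc1ccc(C=O)cc1O | starting material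
2 | 4-methoxy-3-(methoxymethoxy)benzaldehyde | COCOc1cc(C=O)ccc1OC | intermediate
3 | 1-methoxy-1,3-bis(trimethylsilyloxy)buta-1,3-diene | COC(O[Si](C)(C)C)=CC(=C)O[Si](C)(C)C | starting material
4 | methyl (5S)-5-[4-methoxy-3-(methoxymethoxy)phenyl]-3,5-bis(trimethylsilyloxy)pent-2-enoate (not isolated) | COC(=O)C=C(O[Si](C)(C)C)C[C@H](O[Si](C)(C)C)c1ccc(OC)c(OCOC)c1 | intermediate
5 | methyl (5S)-5-hydroxy-5-[4-methoxy-3-(methoxymethoxy)phenyl]-3-oxopentanoate | COC(=O)CC(=O)C[C@H](O)c1ccc(OC)c(OCOC)c1 | intermediate
6 | N,N-dimethylacetamide dimethyl acetal | CC(OC)(OC)N(C)C | starting material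
7 | methyl (5S)-2-[1-(dimethylamino)ethylidene]-5-hydroxy-5-[4-methoxy-3-(methoxymethoxy)phenyl]-3-oxopentanoate (not isolated) | COC(=O)C(=C(C)N(C)C)C(=O)C[C@H](O)c1ccc(OC)c(OCOC)c1 | intermediate
8 | methyl (2S)-2-[4-methoxy-3-(methoxymethoxy)phenyl]-6-methyl-4-oxo-2,3-dihydro-4H-pyran-5-carboxylate | COC(=O)C1=C(C)O[C@H](c2ccc(OC)c(OCOC)c2)CC1=O | intermediate
9 | N-methoxy-N-methylacetamide | CC(=O)N(C)OC | starting material
10 | methyl (2S)-2-[4-methoxy-3-(methoxymethoxy)phenyl]-4-oxo-6-(2-oxopropyl)-2,3-dihydro-4H-pyran-5-carboxylate | COC(=O)C1=C(CC(C)=O)O[C@H](c2ccc(OC)c(OCOC)c2)CC1=O | intermediate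
11 | prenyl bromide (1-bromo-3-methylbut-2-ene) | CC(C)=CCBr | starting material
12 | methyl (2S)-2-[4-methoxy-3-(methoxymethoxy)phenyl]-6-(6-methyl-2-oxohept-5-en-3-yl)-4-oxo-2,3-dihydro-4H-pyran-5-carboxylate (side-chain epimers) | COC(=O)C1=C(C(CC=C(C)C)C(C)=O)O[C@H](c2ccc(OC)c(OCOC)c2)CC1=O | intermediate
13 | (2S)-2-[4-methoxy-3-(methoxymethoxy)phenyl]-8-(3-methylbut-2-enyl)-2,3,6,8-tetrahydro-4H-chromene-4,5,7-trione (C8 epimers, not isolated) | COc1ccc([C@@H]2CC(=O)C3=C(O2)C(CC=C(C)C)C(=O)CC3=O)cc1OCOC | intermediate
14 | (2S)-5,7-dihydroxy-2-[4-methoxy-3-(methoxymethoxy)phenyl]-8-(3-methylbut-2-enyl)chroman-4-one | COc1ccc([C@@H]2CC(=O)c3c(O)cc(O)c(CC=C(C)C)c3O2)cc1OCOC | intermediate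
15 | (2S)-5-hydroxy-7-methoxy-2-[4-methoxy-3-(methoxymethoxy)phenyl]-8-(3-methylbut-2-enyl)chroman-4-one | COc1ccc([C@@H]2CC(=O)c3c(O)cc(OC)c(CC=C(C)C)c3O2)cc1OCOC | intermediate
16 | (2S)-5-hydroxy-2-(3-hydroxy-4-methoxyphenyl)-7-methoxy-8-(3-methylbut-2-enyl)chroman-4-one | COc1ccc([C@@H]2CC(=O)c3c(O)cc(OC)c(CC=C(C)C)c3O2)cc1O | target

**Step count**
Total steps: 8. Longest linear sequence: 8 steps (1 to 16).

**Steps most likely to fail**

1. Step 6 (Proposed new method). Three processes may defeat it:
- deprotonation at C3 in place of C6, followed by β-elimination of O1, which destroys the C2 configuration and, after re-closure, scrambles the prenyl group between C6 and C8;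
- O-acylation by the C7 enolate oxygen to an enol lactone;
- no closure at all, because the conjugated ester is a weak electrophile.

Fallback with known chemistry, setting out from 2 and returning at 15, with ring A bought ready-made:
- Claisen–Schmidt condensation of 2 with commercial 2',6'-dihydroxy-4'-methoxyacetophenone (KOH, EtOH–H2O, rt) should give the chalcone (E)-1-(2,6-dihydroxy-4-methoxyphenyl)-3-[4-methoxy-3-(methoxymethoxy)phenyl]prop-2-en-1-one F1.
- NaOAc in refluxing EtOH closes ring C by oxa-Michael addition to racemic 5-hydroxy-7-methoxy-2-[4-methoxy-3-(methoxymethoxy)phenyl]chroman-4-one F2.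
- Mitsunobu etherification of the 5-hydroxyl with 3-methylbut-2-en-1-ol (PPh3, DIAD, THF) gives racemic 7-methoxy-2-[4-methoxy-3-(methoxymethoxy)phenyl]-5-(3-methylbut-2-enyloxy)chroman-4-one F3.
- A para-Claisen–Cope rearrangement catalysed by Eu(fod)3 (fod = 6,6,7,7,8,8,8-heptafluoro-2,2-dimethyloctane-3,5-dionate; CHCl3, 60 °C) carries the allyl unit through C6 to C8 and gives racemic 5-hydroxy-7-methoxy-2-[4-methoxy-3-(methoxymethoxy)phenyl]-8-(3-methylbut-2-enyl)chroman-4-one F4.
- Chromatography on a chiral stationary phase then delivers 15, and step 8 follows.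

2. Step 4. The amide base may deprotonate C3 rather than the methyl group, with opening of ring C, or the dienolate may react through oxygen or the ester-bearing carbon.

Fallback without a metal base, setting out from 8 and returning at 10:
- Heating 8 with a further equivalent of 6 (toluene, 80 °C) should condense the acetal at the activated methyl group to the dienamine methyl (2S)-6-[2-(dimethylamino)prop-1-enyl]-2-[4-methoxy-3-(methoxymethoxy)phenyl]-4-oxo-2,3-dihydro-4H-pyran-5-carboxylate F5.
- Hydrolysis of the enamine with aqueous AcOH in THF at rt gives 10.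

3. Step 5. The delocalised anion may be alkylated on oxygen or on the ester-bearing carbon instead of the future C8, may take a second prenyl group, or may lactonise onto the ester under carbonate.

Fallback that reverses the order of the two C–C bond formations, setting out from 8 and returning at 12:
- The dienolate of 8 (LiN(SiMe3)2, THF–DMPU, −78 °C) is alkylated with 11 at the terminal carbon to methyl (2S)-2-[4-methoxy-3-(methoxymethoxy)phenyl]-6-(4-methylpent-3-enyl)-4-oxo-2,3-dihydro-4H-pyran-5-carboxylate F6.
- The γ-methylene of this compound is then deprotonated again (LiN(SiMe3)2, THF, −78 °C) and acylated with 9 (AcOH quench), so that the prenyl-bearing carbon is acylated instead of the acylated carbon being alkylated; the product is 12.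

**Further compounds**
F1 | step 6 | (E)-1-(2,6-dihydroxy-4-methoxyphenyl)-3-[4-methoxy-3-(methoxymethoxy)phenyl]prop-2-en-1-one | COCOc1cc(/C=C/C(=O)c2c(O)cc(OC)cc2O)ccc1OC
F2 | step 6 | racemic 5-hydroxy-7-methoxy-2-[4-methoxy-3-(methoxymethoxy)phenyl]chroman-4-one | COCOc1cc(C2CC(=O)c3c(O)cc(OC)cc3O2)ccc1OC
F3 | step 6 | racemic 7-methoxy-2-[4-methoxy-3-(methoxymethoxy)phenyl]-5-(3-methylbut-2-enyloxy)chroman-4-one | COCOc1cc(C2CC(=O)c3c(OCC=C(C)C)cc(OC)cc3O2)ccc1OC
F4 | step 6 | racemic 5-hydroxy-7-methoxy-2-[4-methoxy-3-(methoxymethoxy)phenyl]-8-(3-methylbut-2-enyl)chroman-4-one | COc1ccc(C2CC(=O)c3c(O)cc(OC)c(CC=C(C)C)c3O2)cc1OCOC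
F5 | step 4 | methyl (2S)-6-[2-(dimethylamino)prop-1-enyl]-2-[4-methoxy-3-(methoxymethoxy)phenyl]-4-oxo-2,3-dihydro-4H-pyran-5-carboxylate | COC(=O)C1=C(C=C(C)N(C)C)O[C@H](c2ccc(OC)c(OCOC)c2)CC1=O
F6 | step 5 | methyl (2S)-2-[4-methoxy-3-(methoxymethoxy)phenyl]-6-(4-methylpent-3-enyl)-4-oxo-2,3-dihydro-4H-pyran-5-carboxylate | COC(=O)C1=C(CCC=C(C)C)O[C@H](c2ccc(OC)c(OCOC)c2)CC1=O
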